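**Plan**

1. Labels: ring A is the dimethoxyphenyl ring and ring B the dienone (C1 carbonyl, C2 allyl-bearing, C3–H, C4 quaternary with OMe and the side chain, C5 with OMe, C6–H); the side chain is C8 (CH–CH3, on C4) and C7 (CH–OAc, on ring A).
2. Enabling feature: in ring B the enone bond C2=C3 carries the allyl group on C2 and ends at C3–H, which sits on the fully substituted C4. Read backwards, C3 is an aldehyde carbon that cannot enolise and C2 is the only CH2 next to a vinylogous-ester ketone, so C2=C3 is an aldol-condensation retron.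
3. Cuts, in retrosynthetic order: O–acetyl; C2=C3 (ring B); C5–OMe (methanol onto an ynone); C1–C6 (acetylide acylation); C4–OMe; C3–C4 (formyl anion onto a ketone); C4–C5 (acetylide onto an amide); C7–C8 (aldol).
4. Forward: the chain grows outward from ring A (aldol, alkynyl ketone, dithiane, methyl ether, pentenoyl unit, methanol addition, unmasking); ring B, the only ring made, closes last, and the silyl ether is then exchanged for the acetate.
5. Stereochemistry: C7 and C8 come from an Evans syn-aldol with the (R)-benzyl oxazolidinone; C4 comes from Felkin–Anh addition of 2-lithio-1,3-dithiane next to C8; the ring closure creates no stereocentre.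

Key step: step 11

Assumption: the β-methoxy enone made in step 9 is taken to be the E isomer (C4 and the ketone cis), as expected from allenolate protonation on the side away from C4 and from methoxide-mediated equilibration.

**Route**

Step 1
Reactants: 2 (R)-4-benzyl-3-propionyl-1,3-oxazolidin-2-one; 1 3,4-dimethoxybenzaldehyde
Product: 5 (4R)-4-benzyl-3-[(2R,3R)-3-(3,4-dimethoxyphenyl)-3-hydroxy-2-methylpropanoyl]-1,3-oxazolidin-2-one, via Z-boron enolate 3 (not isolated), via boron aldolate 4 (not isolated)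
Conditions: Bu2BOTf, Et3N, CH2Cl2, 0 °C; then 1, −78 → 0 °C; then aq. NaH2PO4/Na2HPO4 (pH 7), MeOH, H2O2, 0 °C
Reagents that add atoms: none
Why: Evans syn-aldol reaction, in which Z-enolate 3 reacts through a Zimmerman–Traxler chair with the aldehyde on the enolate face opposite the benzyl group of the dipole-opposed oxazolidinone, setting C8 (2R, methyl) and C7 (3R, hydroxyl) together in the syn relationship.

Step 2
Reactants: 5 the syn-aldol adduct
Product: 6 (2R,3R)-3-(3,4-dimethoxyphenyl)-3-hydroxy-N-methoxy-N,2-dimethylpropanamide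
Conditions: MeONHMe·HCl, AlMe3, CH2Cl2, −15 °C → rt; aqueous work-up
Reagents that add atoms: N,O-dimethylhydroxylamine hydrochloride, CNOC.Cl
Why: Weinreb amide formation by aluminium-amide transamidation of the N-acyl oxazolidinone, directed to the exocyclic carbonyl by the aluminium alkoxide of the free β-hydroxyl and leaving C7 and C8 untouched.

Step 3
Reactants: 6 the hydroxy Weinreb amide
Product: 7 (2R,3R)-3-[(tert-butyldimethylsilyl)oxy]-3-(3,4-dimethoxyphenyl)-N-methoxy-N,2-dimethylpropanamide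
Conditions: TBSOTf, 2,6-lutidine, CH2Cl2, −78 → 0 °C
Reagents that add atoms: tert-butyldimethylsilyl trifluoromethanesulfonate, CC(C)(C)[Si](C)(C)OS(=O)(=O)C(F)(F)F
Why: Silyl ether formation with a silyl triflate and a hindered pyridine base gives a robust, non-chelating protecting group for the benzylic hydroxyl through the organolithium and base steps.

Step 4
Reactants: 7 the silylated Weinreb amide; 8 ethynyltrimethylsilane
Product: 10 (4R,5R)-5-[(tert-butyldimethylsilyl)oxy]-5-(3,4-dimethoxyphenyl)-4-methyl-1-(trimethylsilyl)pent-1-yn-3-one, via lithium silylacetylide 9 (not isolated)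
Conditions: 8, n-BuLi, THF, −78 °C; then 7, −78 → 0 °C; H2O quench
Reagents that add atoms: none
Why: Weinreb ketone synthesis with a lithium acetylide; the N-methoxy-N-methylamide takes up one equivalent of 9 and releases the ynone only on quench, so over-addition and epimerisation at C8 are avoided.

Step 5
Reactants: 10 the silyl ynone
Product: 11 (3R,4R,5R)-5-[(tert-butyldimethylsilyl)oxy]-5-(3,4-dimethoxyphenyl)-3-(1,3-dithian-2-yl)-4-methyl-1-(trimethylsilyl)pent-1-yn-3-ol
Conditions: 1,3-dithiane, n-BuLi, THF, −30 °C; then 10, −78 °C; H2O quench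
Reagents that add atoms: 1,3-dithiane, C1CSCSC1 (delivered as 2-lithio-1,3-dithiane, [Li]C1SCCCS1)
Why: Corey–Seebach formyl-anion addition under Felkin–Anh control: with the CH(OSi)Ar group anti to the nucleophile, the methyl beside the carbonyl oxygen and the hydrogen beside the slim alkynyl group, the dithiane carbon enters the Si face and sets C4 as the 3R carbinol (new C–O bond syn to the C8 methyl when the chain is drawn through the dithiane carbon).

Step 6
Reactants: 11 the dithianyl carbinol
Product: 13 2-[(3R,4R,5R)-5-[(tert-butyldimethylsilyl)oxy]-5-(3,4-dimethoxyphenyl)-3-methoxy-4-methylpent-1-yn-3-yl]-1,3-dithiane, via silylalkyne methyl ether 12 (not isolated)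
Conditions: NaH, MeI, THF/DMF, 0 °C → rt; then MeOH, K2CO3, rt
Reagents that add atoms: iodomethane, IC
Why: Williamson etherification of the tertiary alkoxide, followed in the same flask by base-catalysed methanolysis of the alkynyl C–Si bond; the C7 silyl ether and the dithiane tolerate both operations.

Step 7
Reactants: 14 pent-4-enoic acid
Product: 16 N-methoxy-N-methylpent-4-enamide, via acyl imidazole 15 (not isolated)
Conditions: 1,1'-carbonyldiimidazole, CH2Cl2, rt; then MeONHMe·HCl, rt
Reagents that add atoms: N,O-dimethylhydroxylamine hydrochloride, CNOC.Cl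
Why: Amide coupling through the acyl imidazole, a standard preparation of N-methoxy-N-methylamides.

Step 8
Reactants: 13 the terminal alkyne; 16 N-methoxy-N-methylpent-4-enamide
Product: 18 (8R,9R,10R)-10-[(tert-butyldimethylsilyl)oxy]-10-(3,4-dimethoxyphenyl)-8-(1,3-dithian-2-yl)-8-methoxy-9-methyldec-1-en-6-yn-5-one, via alkynyllithium 17 (not isolated)
Conditions: n-BuLi, THF, −78 °C; then 16, −78 → −20 °C; AcOH quench at −78 °C
Reagents that add atoms: none
Why: Weinreb ketone synthesis with the lithium acetylide; the alkyne C–H is far more acidic than the dithiane C–H, and the cold acidic quench keeps the released amine from adding to the ynone.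

Step 9
Reactants: 18 the ynone
Product: 19 (6E,8R,9R,10R)-10-[(tert-butyldimethylsilyl)oxy]-10-(3,4-dimethoxyphenyl)-8-(1,3-dithian-2-yl)-7,8-dimethoxy-9-methyldeca-1,6-dien-5-one
Conditions: NaOMe (0.2 equiv), MeOH/THF, 0 °C → rt
Reagents that add atoms: methanol, CO
Why: Base-catalysed conjugate addition (oxa-Michael) of methanol to the ynone places OMe on C5 only, and both allenolate protonation away from the quaternary C4 and reversible methoxide addition should lead to the E enol ether with C4 and the ketone cis.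

Step 10
Reactants: 19 the β-methoxy enone dithiane
Product: 20 (2R,3E)-2-[(1R,2R)-1-[(tert-butyldimethylsilyl)oxy]-1-(3,4-dimethoxyphenyl)propan-2-yl]-2,3-dimethoxy-5-oxonona-3,8-dienal
Conditions: MeI, CaCO3, MeCN/H2O, 45 °C
Reagents that add atoms: water, O
Why: Alkylative dithiane hydrolysis (S-methylation, then water) under carbonate-buffered, non-oxidising conditions should spare the enol ether, the terminal alkene, the electron-rich arene and the silyl ether; the aldehyde formed has no α-hydrogen.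

Step 11
Reactants: 20 the keto-aldehyde
Product: 24 (4R)-4-[(1R,2R)-1-[(tert-butyldimethylsilyl)oxy]-1-(3,4-dimethoxyphenyl)propan-2-yl]-4,5-dimethoxy-2-(prop-2-en-1-yl)cyclohexa-2,5-dien-1-one, via lithium enolate 21 (not isolated), via lithium aldolate 22 (not isolated), via mesylate 23 (not isolated)
Conditions: LiN(SiMe3)2 (1.1 equiv), THF, −78 °C; then MsCl, −78 → 0 °C; then DBU, 0 °C → rt
Reagents that add atoms: none
Why: LiN(SiMe3)2 removes a proton from the only enolisable position, the CH2 between the ketone and the future allyl group, and lithium enolate 21 adds at once to the aldehyde on C4, which can act only as the electrophile; sulfonylation of aldolate 22 and E1cB loss of methanesulfonate from 23 with DBU then create the C2=C3 bond. The closest known reaction type is the intramolecular aldol condensation of 1,5-keto-aldehydes to cyclohexenones, run here stepwise in one flask. Ring B closes in a 6-(enolexo)-exo-trig mode, the E enol ether holding C4 and the ketone on the same side of C5=C6 so that the enolate carbon reaches the formyl group. No stereocentre is created: the transient centres at C2 and C3 become sp2, and C4, C7 and C8 bear no acidic hydrogen. The step needs regioselective enolisation and attack of the base on C–H and not on the formyl group; the first is secured because C4 is quaternary and C6–H is vinylic, the second by the neopentyl, α-branched aldehyde, the bulky silylamide and −78 °C.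

Step 12
Reactants: 24 the dienone silyl ether
Product: 25 (4R)-4-[(1R,2R)-1-(3,4-dimethoxyphenyl)-1-hydroxypropan-2-yl]-4,5-dimethoxy-2-(prop-2-en-1-yl)cyclohexa-2,5-dien-1-one
Conditions: Bu4NF, AcOH (1:1), THF, 0 °C → rt
Reagents that add atoms: none
Why: Fluoride-mediated desilylation, buffered with acetic acid so that the C7 hydroxyl is released without base-induced addition to the dienone.

Step 13
Reactants: 25 the benzylic alcohol
Product: 26 (1R,2R)-1-(3,4-dimethoxyphenyl)-2-[(1R)-1,2-dimethoxy-4-oxo-5-(prop-2-en-1-yl)cyclohexa-2,5-dien-1-yl]propyl acetate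
Conditions: Ac2O, pyridine, 4-(dimethylamino)pyridine (cat.), CH2Cl2, 0 °C → rt
Reagents that add atoms: acetic anhydride, CC(=O)OC(C)=O
Why: Nucleophile-catalysed acetylation of the secondary alcohol with retention at C7 gives the target.

**Compound list**

1 | 3,4-dimethoxybenzaldehyde | COc1ccc(C=O)cc1OC | starting material
2 | (R)-4-benzyl-3-propionyl-1,3-oxazolidin-2-one | CCC(=O)N1[C@H](Cc2ccccc2)COC1=O | starting material
3 | (Z)-O-dibutylboryl enolate of 2 | CCCCB(CCCC)O/C(=C\C)N1[C@H](Cc2ccccc2)COC1=O | intermediate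
4 | O-dibutylboryl aldolate of 5 | O=C(N1[C@H](Cc2ccccc2)COC1=O)[C@H](C)[C@@H](OB(CCCC)CCCC)c1ccc(OC)c(OC)c1 | intermediate
5 | (4R)-4-benzyl-3-[(2R,3R)-3-(3,4-dimethoxyphenyl)-3-hydroxy-2-methylpropanoyl]-1,3-oxazolidin-2-one | O=C(N1[C@H](Cc2ccccc2)COC1=O)[C@H](C)[C@@H](O)c1ccc(OC)c(OC)c1 | intermediate
6 | (2R,3R)-3-(3,4-dimethoxyphenyl)-3-hydroxy-N-methoxy-N,2-dimethylpropanamide | CON(C)C(=O)[C@H](C)[C@@H](O)c1ccc(OC)c(OC)c1 | intermediate
7 | (2R,3R)-3-[(tert-butyldimethylsilyl)oxy]-3-(3,4-dimethoxyphenyl)-N-methoxy-N,2-dimethylpropanamide | CON(C)C(=O)[C@H](C)[C@@H](O[Si](C)(C)C(C)(C)C)c1ccc(OC)c(OC)c1 | intermediate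
8 | ethynyltrimethylsilane | C#C[Si](C)(C)C | starting material
9 | lithium (trimethylsilyl)acetylide | [Li]C#C[Si](C)(C)C | intermediate
10 | (4R,5R)-5-[(tert-butyldimethylsilyl)oxy]-5-(3,4-dimethoxyphenyl)-4-methyl-1-(trimethylsilyl)pent-1-yn-3-one | C[Si](C)(C)C#CC(=O)[C@H](C)[C@@H](O[Si](C)(C)C(C)(C)C)c1ccc(OC)c(OC)c1 | intermediate
11 | (3R,4R,5R)-5-[(tert-butyldimethylsilyl)oxy]-5-(3,4-dimethoxyphenyl)-3-(1,3-dithian-2-yl)-4-methyl-1-(trimethylsilyl)pent-1-yn-3-ol | S1CCCSC1[C@@](O)([C@H](C)[C@@H](O[Si](C)(C)C(C)(C)C)c1ccc(OC)c(OC)c1)C#C[Si](C)(C)C | intermediate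
12 | O-methyl ether of 11 (trimethylsilyl alkyne retained) | S1CCCSC1[C@@](OC)([C@H](C)[C@@H](O[Si](C)(C)C(C)(C)C)c1ccc(OC)c(OC)c1)C#C[Si](C)(C)C | intermediate
13 | 2-[(3R,4R,5R)-5-[(tert-butyldimethylsilyl)oxy]-5-(3,4-dimethoxyphenyl)-3-methoxy-4-methylpent-1-yn-3-yl]-1,3-dithiane | S1CCCSC1[C@@](OC)([C@H](C)[C@@H](O[Si](C)(C)C(C)(C)C)c1ccc(OC)c(OC)c1)C#C | intermediate
14 | pent-4-enoic acid | C=CCCC(=O)O | starting material
15 | 1-(pent-4-enoyl)imidazole | C=CCCC(=O)n1ccnc1 | intermediate
16 | N-methoxy-N-methylpent-4-enamide | C=CCCC(=O)N(C)OC | intermediate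
17 | lithium acetylide of 13 | S1CCCSC1[C@@](OC)([C@H](C)[C@@H](O[Si](C)(C)C(C)(C)C)c1ccc(OC)c(OC)c1)C#C[Li] | intermediate
18 | (8R,9R,10R)-10-[(tert-butyldimethylsilyl)oxy]-10-(3,4-dimethoxyphenyl)-8-(1,3-dithian-2-yl)-8-methoxy-9-methyldec-1-en-6-yn-5-one | S1CCCSC1[C@@](OC)([C@H](C)[C@@H](O[Si](C)(C)C(C)(C)C)c1ccc(OC)c(OC)c1)C#CC(=O)CCC=C | intermediate
19 | (6E,8R,9R,10R)-10-[(tert-butyldimethylsilyl)oxy]-10-(3,4-dimethoxyphenyl)-8-(1,3-dithian-2-yl)-7,8-dimethoxy-9-methyldeca-1,6-dien-5-one | S1CCCSC1[C@@](OC)([C@H](C)[C@@H](O[Si](C)(C)C(C)(C)C)c1ccc(OC)c(OC)c1)/C(OC)=C\C(=O)CCC=C | intermediate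
20 | (2R,3E)-2-[(1R,2R)-1-[(tert-butyldimethylsilyl)oxy]-1-(3,4-dimethoxyphenyl)propan-2-yl]-2,3-dimethoxy-5-oxonona-3,8-dienal | O=C[C@@](OC)([C@H](C)[C@@H](O[Si](C)(C)C(C)(C)C)c1ccc(OC)c(OC)c1)/C(OC)=C\C(=O)CCC=C | intermediate
21 | lithium enolate of 20 at the CH2 next to the ketone | O=C[C@@](OC)([C@H](C)[C@@H](O[Si](C)(C)C(C)(C)C)c1ccc(OC)c(OC)c1)/C(OC)=C\C(O[Li])=CCC=C | intermediate
22 | lithium aldolate (ring B closed, C3–OLi, C2–H; mixture at C2 and C3) | C=CCC1C(O[Li])[C@@](OC)([C@H](C)[C@@H](O[Si](C)(C)C(C)(C)C)c2ccc(OC)c(OC)c2)C(OC)=CC1=O | intermediate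
23 | C3 methanesulfonate of the aldol (mixture at C2 and C3) | C=CCC1C(OS(C)(=O)=O)[C@@](OC)([C@H](C)[C@@H](O[Si](C)(C)C(C)(C)C)c2ccc(OC)c(OC)c2)C(OC)=CC1=O | intermediate
24 | (4R)-4-[(1R,2R)-1-[(tert-butyldimethylsilyl)oxy]-1-(3,4-dimethoxyphenyl)propan-2-yl]-4,5-dimethoxy-2-(prop-2-en-1-yl)cyclohexa-2,5-dien-1-one | C=CCC1=C[C@@](OC)([C@H](C)[C@@H](O[Si](C)(C)C(C)(C)C)c2ccc(OC)c(OC)c2)C(OC)=CC1=O | intermediate
25 | (4R)-4-[(1R,2R)-1-(3,4-dimethoxyphenyl)-1-hydroxypropan-2-yl]-4,5-dimethoxy-2-(prop-2-en-1-yl)cyclohexa-2,5-dien-1-one | C=CCC1=C[C@@](OC)([C@H](C)[C@@H](O)c2ccc(OC)c(OC)c2)C(OC)=CC1=O | intermediate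
26 | (1R,2R)-1-(3,4-dimethoxyphenyl)-2-[(1R)-1,2-dimethoxy-4-oxo-5-(prop-2-en-1-yl)cyclohexa-2,5-dien-1-yl]propyl acetate | C=CCC1=C[C@@](OC)([C@H](C)[C@@H](OC(C)=O)c2ccc(OC)c(OC)c2)C(OC)=CC1=O | target

**Step count**

Total: 13 steps. Longest linear sequence: 12 steps (steps 1–6 and 8–13, from 2); step 7 prepares amide 16 on a side branch.

**Steps most likely to fail**

Step 11 (ring closure). The silylamide may add to the formyl group, the aldolate may revert before it is trapped, or the elimination may stall. The fallback makes the same C2=C3 bond by an intramolecular Horner–Wadsworth–Emmons reaction, in which a phosphonate on C2 makes that carbon acidic enough for a mild amine base and renders the elimination irreversible. It would set out from dithiane 19. Deprotonation with LiN(iPr)2 at −78 °C, trapping with ClP(OEt)2 and air oxidation should give diethyl [(6E,8R,9R,10R)-10-[(tert-butyldimethylsilyl)oxy]-10-(3,4-dimethoxyphenyl)-8-(1,3-dithian-2-yl)-7,8-dimethoxy-9-methyl-5-oxodeca-1,6-dien-4-yl]phosphonate F1. MeI/CaCO3 in aqueous MeCN would then unmask diethyl [(6E,8R,9R,10R)-10-[(tert-butyldimethylsilyl)oxy]-10-(3,4-dimethoxyphenyl)-8-formyl-7,8-dimethoxy-9-methyl-5-oxodeca-1,6-dien-4-yl]phosphonate F2. LiCl and DBU in MeCN should close ring B, returning to the route at dienone 24.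

Step 5 (quaternary centre). Facial selectivity may be poor, because in the open transition state the β-silyloxy centre does not reinforce the Felkin–Anh preference set by C8; the basic nucleophile may also abstract the C8 proton. The fallback introduces the two carbon substituents in the opposite order under 1,3-chelation control, where attack anti to the C8 methyl and 1,3-anti to the C7 oxygen is the same, required face. It would set out from hydroxy amide 6:
- CH2=CHMgBr (excess, THF, −78 → 0 °C, acidic quench) should give (4R,5R)-5-(3,4-dimethoxyphenyl)-5-hydroxy-4-methylpent-1-en-3-one F3.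
- Me3SiC≡CMgBr (excess, −78 °C) should add to the magnesium alkoxide chelate to give (3R,4R,5R)-5-(3,4-dimethoxyphenyl)-4-methyl-3-[(trimethylsilyl)ethynyl]pent-1-ene-3,5-diol F4.
- TBSCl/imidazole in DMF should silylate only the secondary hydroxyl, giving (3R,4R,5R)-5-[(tert-butyldimethylsilyl)oxy]-5-(3,4-dimethoxyphenyl)-4-methyl-3-[(trimethylsilyl)ethynyl]pent-1-en-3-ol F5.
- OsO4 (cat.), NaIO4 and 2,6-lutidine in aqueous dioxane should cleave the vinyl group to (2R,3R,4R)-4-[(tert-butyldimethylsilyl)oxy]-4-(3,4-dimethoxyphenyl)-2-hydroxy-3-methyl-2-[(trimethylsilyl)ethynyl]butanal F6.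
- Propane-1,3-dithiol with MgBr2·OEt2 would convert F6 into carbinol 11, where the main route resumes.

Step 12 (desilylation). The liberated C7 oxygen may add to C3 or C5 of the dienone (five-membered ring closure) before it is acetylated. The fallback exchanges the silyl ether for the acetate without a free alcohol: Ac2O with catalytic Cu(OTf)2 in CH2Cl2 at 0 °C acylates the silyl ether oxygen directly. It sets out from 24 and arrives at target 26 in one operation, with no new compound (F0).

**Further compounds**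

F1 | step 11 | diethyl [(6E,8R,9R,10R)-10-[(tert-butyldimethylsilyl)oxy]-10-(3,4-dimethoxyphenyl)-8-(1,3-dithian-2-yl)-7,8-dimethoxy-9-methyl-5-oxodeca-1,6-dien-4-yl]phosphonate | S1CCCSC1[C@@](OC)([C@H](C)[C@@H](O[Si](C)(C)C(C)(C)C)c1ccc(OC)c(OC)c1)/C(OC)=C\C(=O)C(CC=C)P(=O)(OCC)OCC
F2 | step 11 | diethyl [(6E,8R,9R,10R)-10-[(tert-butyldimethylsilyl)oxy]-10-(3,4-dimethoxyphenyl)-8-formyl-7,8-dimethoxy-9-methyl-5-oxodeca-1,6-dien-4-yl]phosphonate | O=C[C@@](OC)([C@H](C)[C@@H](O[Si](C)(C)C(C)(C)C)c1ccc(OC)c(OC)c1)/C(OC)=C\C(=O)C(CC=C)P(=O)(OCC)OCC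
F3 | step 5 | (4R,5R)-5-(3,4-dimethoxyphenyl)-5-hydroxy-4-methylpent-1-en-3-one | C=CC(=O)[C@H](C)[C@@H](O)c1ccc(OC)c(OC)c1
F4 | step 5 | (3R,4R,5R)-5-(3,4-dimethoxyphenyl)-4-methyl-3-[(trimethylsilyl)ethynyl]pent-1-ene-3,5-diol | C=C[C@@](O)([C@H](C)[C@@H](O)c1ccc(OC)c(OC)c1)C#C[Si](C)(C)C
F5 | step 5 | (3R,4R,5R)-5-[(tert-butyldimethylsilyl)oxy]-5-(3,4-dimethoxyphenyl)-4-methyl-3-[(trimethylsilyl)ethynyl]pent-1-en-3-ol | C=C[C@@](O)([C@H](C)[C@@H](O[Si](C)(C)C(C)(C)C)c1ccc(OC)c(OC)c1)C#C[Si](C)(C)C
F6 | step 5 | (2R,3R,4R)-4-[(tert-butyldimethylsilyl)oxy]-4-(3,4-dimethoxyphenyl)-2-hydroxy-3-methyl-2-[(trimethylsilyl)ethynyl]butanal | O=C[C@@](O)([C@H](C)[C@@H](O[Si](C)(C)C(C)(C)C)c1ccc(OC)c(OC)c1)C#C[Si](C)(C)C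
F0 | step 12 | none | none
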